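**Retrosynthetic overview**
- The oxirane is made late by Shi epoxidation of the prenyl alkene, and one fluoride desilylation ends the route.
- The strategy rests on the benzyl ring attached to the quaternary lactone carbon C5: a 1,3,4-trisubstituted benzene (C1 bears the CH2 to C5, C3 the prenyl-derived chain, C4 the oxygen). Its six carbons are cut into C3–C6 of a 5-substituted 2-pyrone and the two sp carbons of a siloxyalkyne, joined by [4+2] cycloaddition and CO2 extrusion.
- The pyrone is attached to C5 by enantioselective phase-transfer alkylation of the racemic 5-H butenolide with 5-(bromomethyl)-2-pyrone (from coumalic acid). The siloxyalkyne comes from ethyl 4-methylpent-3-enoate by ynolate homologation and O-silylation.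
- Ring order: butenolide first (aldol–lactonisation of methyl 4-hydroxyphenylpyruvate with methyl glyoxylate), then the benzene ring (key step), then the oxirane.

Key step: step 8

Remark on numbering: the butenolide is numbered O1, C2 (lactone C=O), C3 (oxygenated), C4 (aryl), C5 (quaternary), and compound names follow this numbering.
Remark on protecting groups: triisopropylsilyl is used on all three oxygens (instead of a mixed set), so that the ethers survive carbonate base, 110 °C and the buffered epoxidation and fall in one final operation.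
Assumption: the sense of induction of the phase-transfer catalyst on this substrate cannot be predicted with confidence; its two enantiomers are equally available, and the route is written for the one that a first trial shows to deliver the (5R) product.

**Route**

Step 1
Reactants: 1 4-hydroxyphenylpyruvic acid
Product: 2 methyl 3-(4-hydroxyphenyl)-2-oxopropanoate (methyl 4-hydroxyphenylpyruvate, largely enolised)
Conditions: MeI (1.0 equiv), DBU (1.0 equiv), DMF, 0 °C
Reagents that add atoms: iodomethane, CI
Why: SN2 esterification of the carboxylate; with one equivalent of amidine base only the carboxylic acid is ionised, so the phenol and the enol should stay unmethylated.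

Step 2
Reactants: 2 methyl 3-(4-hydroxyphenyl)-2-oxopropanoate; 3 methyl glyoxylate
Product: 5 racemic methyl 3-hydroxy-4-(4-hydroxyphenyl)-2-oxo-2,5-dihydrofuran-5-carboxylate, via aldol adduct 4 (not isolated)
Conditions: Et3N (1.2 equiv), THF, 0 °C to rt; 1 M HCl work-up
Reagents that add atoms: none
Why: Aldol addition of the benzylic carbon of the arylpyruvate to the very electrophilic aldehyde, then lactonisation of the new hydroxyl onto the alpha-keto ester with loss of methanol and enolisation (isotetronic acid synthesis); C5 is formed racemic and is flattened again at the enolate stage of step 6.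

Step 3
Reactants: 5 racemic methyl 3-hydroxy-4-(4-hydroxyphenyl)-2-oxo-2,5-dihydrofuran-5-carboxylate
Product: 6 racemic methyl 2-oxo-3-(triisopropylsilyloxy)-4-[4-(triisopropylsilyloxy)phenyl]-2,5-dihydrofuran-5-carboxylate
Conditions: TIPSCl (2.4 equiv), imidazole, DMF, rt
Reagents that add atoms: triisopropylsilyl chloride, CC(C)[Si](Cl)(C(C)C)C(C)C
Why: Imidazole-promoted O-silylation of the two acidic hydroxyls (phenol and C3 enol); the mild base should not form the 2-silyloxyfuran, and the bulky C3 silyl ether shields C3 in step 6.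

Step 4
Reactants: 7 coumalic acid
Product: 8 5-(hydroxymethyl)-2H-pyran-2-one
Conditions: BH3·SMe2, THF, 0 °C to rt; aqueous work-up
Reagents that add atoms: none
Why: Chemoselective borane reduction of a carboxylic acid through its acyloxyborane, which should be much faster than reduction of the lactone carbonyl or hydroboration of the electron-poor pyranone alkenes.

Step 5
Reactants: 8 5-(hydroxymethyl)-2H-pyran-2-one
Product: 9 5-(bromomethyl)-2H-pyran-2-one
Conditions: CBr4, PPh3, CH2Cl2, 0 °C
Reagents that add atoms: carbon tetrabromide, BrC(Br)(Br)Br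
Why: Appel bromination of the primary allylic alcohol under neutral conditions that leave the base-sensitive pyranone intact.

Step 6
Reactants: 6 racemic methyl 2-oxo-3-(triisopropylsilyloxy)-4-[4-(triisopropylsilyloxy)phenyl]-2,5-dihydrofuran-5-carboxylate; 9 5-(bromomethyl)-2H-pyran-2-one
Product: 10 methyl (5R)-2-oxo-5-[(2-oxo-2H-pyran-5-yl)methyl]-3-(triisopropylsilyloxy)-4-[4-(triisopropylsilyloxy)phenyl]-2,5-dihydrofuran-5-carboxylate
Conditions: 3,4,5-trifluorophenyl-NAS bromide (spiro bis-binaphthyl ammonium bromide, 2 mol%; enantiomer chosen to give 10), Cs2CO3 (solid), toluene, −20 °C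
Reagents that add atoms: none
Why: Proposed new method: carbonate removes the acidic C5–H (alpha to the ester, vinylogous to the lactone) to give a planar furan-2-olate that pairs with the chiral ammonium cation, which should shield one face so that SN2 attack on the allylic bromide sets the (5R) quaternary centre, with C5 preferred over C3 because C3 carries the bulky silyloxy group and C5 attack keeps the conjugated butenolide; the closest known reactions are asymmetric phase-transfer benzylations of phthalide-3-carboxylic esters, cyclic beta-keto esters and alpha-alkoxycarbonyl lactones.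

Step 7
Reactants: 11 ethyl 4-methylpent-3-enoate
Product: 14 triisopropyl[(5-methylhex-4-en-1-yn-1-yl)oxy]silane, via lithium dibromoenolate 12 (not isolated), via lithium ynolate 13 (not isolated)
Conditions: CH2Br2, lithium 2,2,6,6-tetramethylpiperidide, THF, −78 °C; LiN(SiMe3)2; n-BuLi, −78 °C to rt; TIPSOTf, −78 °C to 0 °C
Reagents that add atoms: dibromomethane, BrCBr; triisopropylsilyl trifluoromethanesulfonate, CC(C)[Si](OS(=O)(=O)C(F)(F)F)(C(C)C)C(C)C
Why: Kowalski ynolate homologation: LiCHBr2 adds to the ester, the derived dibromoenolate undergoes bromine–lithium exchange and 1,2-shift to the ynolate, and the hindered silyl triflate should trap it on oxygen.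

Step 8
Reactants: 10 methyl (5R)-2-oxo-5-[(2-oxo-2H-pyran-5-yl)methyl]-3-(triisopropylsilyloxy)-4-[4-(triisopropylsilyloxy)phenyl]-2,5-dihydrofuran-5-carboxylate; 14 triisopropyl[(5-methylhex-4-en-1-yn-1-yl)oxy]silane
Product: 16 methyl (5R)-5-{[3-(3-methylbut-2-en-1-yl)-4-(triisopropylsilyloxy)phenyl]methyl}-2-oxo-3-(triisopropylsilyloxy)-4-[4-(triisopropylsilyloxy)phenyl]-2,5-dihydrofuran-5-carboxylate, via bridged bicyclic lactone 15 (not isolated)
Conditions: 14 (3 equiv), toluene (1 M), 110 °C, sealed tube, base-washed glass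
Reagents that add atoms: none
Why: Proposed new method: the electron-rich siloxyalkyne 14 should add across C3 and C6 of the electron-poor 2-pyrone of 10 in a [4+2] cycloaddition with inverse electron demand, the bond from the nucleophilic alkyne carbon (the one carrying the prenyl CH2) to pyrone C6 running ahead of the bond from the oxygenated carbon to pyrone C3; the closest known reactions are the thermal Diels–Alder/retro-Diels–Alder benzannulations of 2-pyrones with ynamines, alkoxyalkynes and alkynylboronates and the silver-catalysed inverse-demand cycloadditions of siloxyalkynes with 1,2-diazines. The bridged 2-oxabicyclo[2.2.2]octadienone 15 then loses CO2 by cycloreversion, driven by aromatisation, so the benzene ring is closed by cycloaddition followed by extrusion and contains pyrone C3 to C6 and both alkyne carbons. No stereocentre is created, since the bridgehead centres of 15 vanish on aromatisation, and the quaternary C5, which has no acidic hydrogen, is not touched. The step needs one regiochemistry, secured by pairing the more nucleophilic alkyne terminus with the delta carbon C6 of the pyranone dienoate, its most electrophilic ring position, which puts the silyloxy group para and the prenyl group meta to the CH2 link. The silyl ethers, the methyl ester and the butenolide should be inert to heat alone, and 110 °C is chosen because triisopropylsiloxyalkynes tolerate this range in thermal benzannulations with vinylketenes, whereas rearrangement to silylketenes is expected at higher temperature.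

Step 9
Reactants: 16 methyl (5R)-5-{[3-(3-methylbut-2-en-1-yl)-4-(triisopropylsilyloxy)phenyl]methyl}-2-oxo-3-(triisopropylsilyloxy)-4-[4-(triisopropylsilyloxy)phenyl]-2,5-dihydrofuran-5-carboxylate
Product: 17 methyl (5R)-5-{[3-{[(2R)-3,3-dimethyloxiran-2-yl]methyl}-4-(triisopropylsilyloxy)phenyl]methyl}-2-oxo-3-(triisopropylsilyloxy)-4-[4-(triisopropylsilyloxy)phenyl]-2,5-dihydrofuran-5-carboxylate
Conditions: D-fructose-derived Shi ketone (1,2:4,5-di-O-isopropylidene-β-D-erythro-2,3-hexodiulo-2,6-pyranose, 30 mol%), Oxone (2KHSO5·KHSO4·K2SO4), K2CO3, Bu4NHSO4, MeCN/CH2(OMe)2/aq. Na2B4O7 buffer, 0 °C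
Reagents that add atoms: potassium peroxymonosulfate, [K+].[O-]S(=O)(=O)OO
Why: Shi epoxidation: the chiral dioxirane should deliver oxygen through a spiro transition state to one face of the trisubstituted alkene, giving the (R) oxirane under reagent control whatever the remote C5, while the hindered C3=C4 enol ether conjugated to the lactone reacts far more slowly than the isolated electron-rich alkene.

Step 10
Reactants: 17 methyl (5R)-5-{[3-{[(2R)-3,3-dimethyloxiran-2-yl]methyl}-4-(triisopropylsilyloxy)phenyl]methyl}-2-oxo-3-(triisopropylsilyloxy)-4-[4-(triisopropylsilyloxy)phenyl]-2,5-dihydrofuran-5-carboxylate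
Product: 18 methyl (5R)-5-{[3-{[(2R)-3,3-dimethyloxiran-2-yl]methyl}-4-hydroxyphenyl]methyl}-3-hydroxy-4-(4-hydroxyphenyl)-2-oxo-2,5-dihydrofuran-5-carboxylate (CNP0331593.1)
Conditions: Bu4NF (4 equiv), AcOH (4 equiv), THF, 0 °C to rt
Reagents that add atoms: none
Why: Fluoride cleavage of the three Si–O bonds (two aryl silyl ethers and the enol silyl ether); the acetic acid buffer should keep the freed phenol next to the oxirane chain protonated so that it does not open the epoxide, and the methyl ester, lactone and both stereocentres are not affected.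

**Compound list**
1 | 4-hydroxyphenylpyruvic acid | OC(=O)C(=O)Cc1ccc(O)cc1 | starting material
2 | methyl 3-(4-hydroxyphenyl)-2-oxopropanoate | COC(=O)C(=O)Cc1ccc(O)cc1 | intermediate
3 | methyl glyoxylate | COC(=O)C=O | starting material
4 | dimethyl 2-hydroxy-3-(4-hydroxyphenyl)-4-oxopentanedioate (aldol adduct, stereoisomer mixture) | COC(=O)C(O)C(c1ccc(O)cc1)C(=O)C(=O)OC | intermediate
5 | racemic methyl 3-hydroxy-4-(4-hydroxyphenyl)-2-oxo-2,5-dihydrofuran-5-carboxylate | COC(=O)C1OC(=O)C(O)=C1c1ccc(O)cc1 | intermediate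
6 | racemic methyl 2-oxo-3-(triisopropylsilyloxy)-4-[4-(triisopropylsilyloxy)phenyl]-2,5-dihydrofuran-5-carboxylate | COC(=O)C1OC(=O)C(O[Si](C(C)C)(C(C)C)C(C)C)=C1c1ccc(O[Si](C(C)C)(C(C)C)C(C)C)cc1 | intermediate
7 | coumalic acid (2-oxo-2H-pyran-5-carboxylic acid) | OC(=O)C1=COC(=O)C=C1 | starting material
8 | 5-(hydroxymethyl)-2H-pyran-2-one | OCC1=COC(=O)C=C1 | intermediate
9 | 5-(bromomethyl)-2H-pyran-2-one | BrCC1=COC(=O)C=C1 | intermediate
10 | methyl (5R)-2-oxo-5-[(2-oxo-2H-pyran-5-yl)methyl]-3-(triisopropylsilyloxy)-4-[4-(triisopropylsilyloxy)phenyl]-2,5-dihydrofuran-5-carboxylate | COC(=O)[C@]1(CC2=COC(=O)C=C2)OC(=O)C(O[Si](C(C)C)(C(C)C)C(C)C)=C1c1ccc(O[Si](C(C)C)(C(C)C)C(C)C)cc1 | intermediate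
11 | ethyl 4-methylpent-3-enoate | CCOC(=O)CC=C(C)C | starting material
12 | lithium 1,1-dibromo-5-methylhexa-1,4-dien-2-olate | [Li+].[O-]C(CC=C(C)C)=C(Br)Br | intermediate
13 | lithium 5-methylhex-4-en-1-yn-1-olate | [Li+].[O-]C#CCC=C(C)C | intermediate
14 | triisopropyl[(5-methylhex-4-en-1-yn-1-yl)oxy]silane | CC(C)=CCC#CO[Si](C(C)C)(C(C)C)C(C)C | intermediate
15 | bridged 2-oxabicyclo[2.2.2]octa-5,7-dien-3-one cycloadduct of 10 and 14 (bridgehead diastereomers, C5 of the butenolide R) | COC(=O)[C@]1(CC2=CC3C(=O)OC2C(CC=C(C)C)=C3O[Si](C(C)C)(C(C)C)C(C)C)OC(=O)C(O[Si](C(C)C)(C(C)C)C(C)C)=C1c1ccc(O[Si](C(C)C)(C(C)C)C(C)C)cc1 | intermediate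
16 | methyl (5R)-5-{[3-(3-methylbut-2-en-1-yl)-4-(triisopropylsilyloxy)phenyl]methyl}-2-oxo-3-(triisopropylsilyloxy)-4-[4-(triisopropylsilyloxy)phenyl]-2,5-dihydrofuran-5-carboxylate | COC(=O)[C@]1(Cc2ccc(O[Si](C(C)C)(C(C)C)C(C)C)c(CC=C(C)C)c2)OC(=O)C(O[Si](C(C)C)(C(C)C)C(C)C)=C1c1ccc(O[Si](C(C)C)(C(C)C)C(C)C)cc1 | intermediate
17 | methyl (5R)-5-{[3-{[(2R)-3,3-dimethyloxiran-2-yl]methyl}-4-(triisopropylsilyloxy)phenyl]methyl}-2-oxo-3-(triisopropylsilyloxy)-4-[4-(triisopropylsilyloxy)phenyl]-2,5-dihydrofuran-5-carboxylate | COC(=O)[C@]1(Cc2ccc(O[Si](C(C)C)(C(C)C)C(C)C)c(C[C@H]3OC3(C)C)c2)OC(=O)C(O[Si](C(C)C)(C(C)C)C(C)C)=C1c1ccc(O[Si](C(C)C)(C(C)C)C(C)C)cc1 | intermediate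
18 | methyl (5R)-5-{[3-{[(2R)-3,3-dimethyloxiran-2-yl]methyl}-4-hydroxyphenyl]methyl}-3-hydroxy-4-(4-hydroxyphenyl)-2-oxo-2,5-dihydrofuran-5-carboxylate | COC(=O)[C@]1(Cc2ccc(O)c(C[C@H]3OC3(C)C)c2)OC(=O)C(O)=C1c1ccc(O)cc1 | target

**Step count**
Total: 10 steps. Longest linear sequence: 7 steps (steps 1, 2, 3, 6, 8, 9, 10, from 4-hydroxyphenylpyruvic acid).

**Steps most likely to fail**

Step 8. The siloxyalkyne may be consumed by thermal silyl migration and oligomerisation faster than it adds to the only weakly electron-poor 5-alkylpyrone, or the cycloaddition may not start at a temperature the alkyne survives. The fallback gives up the pyrone and brings in the finished arene as a benzylic bromide by known chemistry; it sets out from 6 and returns at 16. Commercial methyl 4-hydroxybenzoate is C-prenylated ortho to oxygen as its sodium phenoxide (NaH, prenyl bromide, toluene) to give methyl 4-hydroxy-3-(3-methylbut-2-en-1-yl)benzoate F1. Silylation (TIPSCl, imidazole, DMF) gives methyl 3-(3-methylbut-2-en-1-yl)-4-(triisopropylsilyloxy)benzoate F2. Reduction (i-Bu2AlH, CH2Cl2, −78 °C) gives [3-(3-methylbut-2-en-1-yl)-4-(triisopropylsilyloxy)phenyl]methanol F3, and Appel bromination (CBr4, PPh3) gives 4-(bromomethyl)-2-(3-methylbut-2-en-1-yl)-1-(triisopropylsilyloxy)benzene F4. Alkylation of 6 with F4 (Cs2CO3, MeCN, 0 °C) should give racemic 16 F5. Preparative chromatography on a chiral stationary phase then separates 16 from its (5S) antipode F6, which is set aside.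

Step 6. The ion pair may discriminate poorly between the two faces of the planar furanolate (low enantiomeric purity), or some attack may occur through C3. The fallback replaces catalytic enantiocontrol by resolution; it sets out from 6 (with 9) and returns at 10. Plain carbonate alkylation (Cs2CO3, MeCN, 0 °C) should give racemic methyl 2-oxo-5-[(2-oxo-2H-pyran-5-yl)methyl]-3-(triisopropylsilyloxy)-4-[4-(triisopropylsilyloxy)phenyl]-2,5-dihydrofuran-5-carboxylate F7. Preparative chromatography on a chiral stationary phase then delivers 10 and leaves the (5S) enantiomer F8.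

Step 7. The carbenoid and amide bases may deprotonate the doubly activated CH2 of the beta,gamma-unsaturated ester instead of adding to the carbonyl, and the skipped enyne may isomerise under the strongly basic conditions. The fallback reaches the same ynolate from an acetylide; it sets out from 11 and returns at 13 (and so at 14). Reduction of 11 (i-Bu2AlH, CH2Cl2, −78 °C) gives 4-methylpent-3-enal F9, used crude. Dibromo-olefination (CBr4, PPh3, CH2Cl2, 0 °C, first stage of the Corey–Fuchs sequence) gives 1,1-dibromo-5-methylhexa-1,4-diene F10. n-BuLi (2 equiv, THF, −78 °C) converts it into lithium 5-methylhex-4-en-1-yn-1-ide F11 in the flask. Oxidation with lithium tert-butyl peroxide (from t-BuOOH and LiN(SiMe3)2, −78 to 0 °C) gives ynolate 13, which is silylated with TIPSOTf as in step 7.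

**Further compounds**
F1 | step 8 | methyl 4-hydroxy-3-(3-methylbut-2-en-1-yl)benzoate | COC(=O)c1ccc(O)c(CC=C(C)C)c1
F2 | step 8 | methyl 3-(3-methylbut-2-en-1-yl)-4-(triisopropylsilyloxy)benzoate | COC(=O)c1ccc(O[Si](C(C)C)(C(C)C)C(C)C)c(CC=C(C)C)c1
F3 | step 8 | [3-(3-methylbut-2-en-1-yl)-4-(triisopropylsilyloxy)phenyl]methanol | OCc1ccc(O[Si](C(C)C)(C(C)C)C(C)C)c(CC=C(C)C)c1
F4 | step 8 | 4-(bromomethyl)-2-(3-methylbut-2-en-1-yl)-1-(triisopropylsilyloxy)benzene | BrCc1ccc(O[Si](C(C)C)(C(C)C)C(C)C)c(CC=C(C)C)c1
F5 | step 8 | racemic methyl 5-{[3-(3-methylbut-2-en-1-yl)-4-(triisopropylsilyloxy)phenyl]methyl}-2-oxo-3-(triisopropylsilyloxy)-4-[4-(triisopropylsilyloxy)phenyl]-2,5-dihydrofuran-5-carboxylate | COC(=O)C1(Cc2ccc(O[Si](C(C)C)(C(C)C)C(C)C)c(CC=C(C)C)c2)OC(=O)C(O[Si](C(C)C)(C(C)C)C(C)C)=C1c1ccc(O[Si](C(C)C)(C(C)C)C(C)C)cc1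
F6 | step 8 | (5S) enantiomer of 16 | COC(=O)[C@@]1(Cc2ccc(O[Si](C(C)C)(C(C)C)C(C)C)c(CC=C(C)C)c2)OC(=O)C(O[Si](C(C)C)(C(C)C)C(C)C)=C1c1ccc(O[Si](C(C)C)(C(C)C)C(C)C)cc1
F7 | step 6 | racemic methyl 2-oxo-5-[(2-oxo-2H-pyran-5-yl)methyl]-3-(triisopropylsilyloxy)-4-[4-(triisopropylsilyloxy)phenyl]-2,5-dihydrofuran-5-carboxylate | COC(=O)C1(CC2=COC(=O)C=C2)OC(=O)C(O[Si](C(C)C)(C(C)C)C(C)C)=C1c1ccc(O[Si](C(C)C)(C(C)C)C(C)C)cc1
F8 | step 6 | (5S) enantiomer of 10 | COC(=O)[C@@]1(CC2=COC(=O)C=C2)OC(=O)C(O[Si](C(C)C)(C(C)C)C(C)C)=C1c1ccc(O[Si](C(C)C)(C(C)C)C(C)C)cc1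
F9 | step 7 | 4-methylpent-3-enal | CC(C)=CCC=O
F10 | step 7 | 1,1-dibromo-5-methylhexa-1,4-diene | CC(C)=CCC=C(Br)Br
F11 | step 7 | lithium 5-methylhex-4-en-1-yn-1-ide | [Li+].[C-]#CCC=C(C)C
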